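**Route in outline (numbers used throughout):** 1 → 3 (via 2); 3 + 4 → 6 (via 5) → 8 (via 7); 9 + 10 → 12 (via 11); 8 + 12 → 14 (via 13) → 15 → 16.

## The problem

7-O-Methylluteone (16) is an isoflavone: a chromone (ring A fused to the pyranone ring C) with a 2,4-dihydroxyphenyl ring B on C3. It has no stereocentre, so nothing has to be controlled in space and the whole difficulty is regiochemical. Ring A is hexasubstituted and fully differentiated: a chelated hydroxyl at C5, a prenyl group at C6, a methoxyl at C7 and hydrogen at C8. Prenylating a preformed 5,7-dioxygenated chromone has to choose between C6, C8 and oxygen, and Claisen relays from O5 or O7 put a reverse-prenyl group on C6 or C8 or a prenyl group on C8; the C6 prenyl group between two oxygens is therefore the central problem, followed by methylation of O7 alone among four phenolic oxygens. The functional groups limit the reagents: the prenyl alkene adds the neighbouring 5-hydroxyl under strong acid and rules out hydrogenolysis, ring B is an electron-rich resorcinol that needs base-stable masks, and the unsubstituted CH of ring C (C2) is open to nucleophiles with ring opening. The feature that offers a way round is the oxidation pattern of ring A: C5 and C7 are both at the carbonyl level and flank C6, so ring A is a masked cyclohexane-1,3-dione. Its carbons map onto C2 and C3 of a pyranone (C8a, C4a), a methyl group on C2 (C8), an ester on C3 (C5), and the carbonyl and α-carbon of a 5-methylhex-4-enoate (C7, C6), whose remaining carbons are the prenyl group.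

## Retrosynthesis

**16 ⇒ 15.** The two phenolic O–H bonds of ring B are traced back to the O–CH2 bonds of two methoxymethyl acetals. Acetals are preferred to benzyl ethers (hydrogenolysis would reduce the prenyl alkene) and to methyl ethers (Lewis-acid cleavage could not spare the 7-methoxyl), and they are inert to the amide base of the key step. 15 is no simpler than 16. The forward step must be an acetal solvolysis mild enough to leave the prenyl alkene and the adjacent 5-hydroxyl alone.

**15 ⇒ 14.** The O7–CH3 bond is cut. Methylating late is dictated by the key step, in which both ring A oxygens are born as enolates. It is affordable because the oxygens of 14 are already different: ring B is masked, O5 is locked in a hydrogen bond to the C4 carbonyl, and O7 is a vinylogous acid. The forward step is one mono-alkylation whose selectivity rests on that chelation.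

**14 ⇒ 8 + 12 (key disconnection).** Ring A is cut at C7–C8 and C5–C6, a retro-Claisen/retro-Dieckmann pair. This gives pyranone ester 8, which keeps rings C and B, and the open-chain ester 12, which holds C6, C7 and the whole prenyl group. The neighbouring cuts are less attractive:
- opening ring C (deoxybenzoin logic) leaves a prenylated phloroglucinol whose two ortho hydroxyls cannot easily be told apart;
- cutting ring A at C4a–C5 and C8–C8a (cycloaddition logic) needs an activated pyranone dienophile and a fragile diene.

The simplification is large: the hexasubstituted benzene ring and the regiochemical problem vanish together, because the prenyl group sits on the α-carbon of 12 and can only end up between the two new oxygens. The forward reaction must metalate the C2 methyl group of 8, acylate it with an enolisable ester and close the 1,3-dione in the same flask without opening the pyranone.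

**8 ⇒ 6.** The pyranone is cut at O1–C6 and C5–C6 (pyranone numbering), which removes the unsubstituted ring CH as a one-carbon unit at the formic acid level and leaves the acyclic triacylmethane 6; enaminone 7 is the forward intermediate. Attaching ring B to a halogenated pyranone by cross-coupling was set aside because it costs a halogenation, a boronic acid and two further steps. Forward, the one-carbon donor must condense at the benzylic methylene and not at the acetyl methyl group, and must not react again with the activated methyl group of 8.

**6 ⇒ 3 + 4.** The bond between the central carbon of 6 and the arylacetyl carbonyl is cut, giving acid 3 (activated as imidazolide 5) and methyl acetoacetate 4. Forming the other C–CO bond instead would require a prior chain extension of 3. The forward step must acylate at carbon and run without strong acid because of the acetals.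

**3 ⇒ 1.** The acetal O–C bonds of 3 are cut to reach commercial acid 1. The carboxyl group is alkylated as well (ester 2) and is released again by saponification in the same operation.

**12 ⇒ 9 + 10.** Ester 12 is cut at C2–C3, the retron of an ortho ester Claisen rearrangement through ketene acetal 11. Alcohol 9 and ortho ester 10 are bulk chemicals, and no alkene geometry is at stake because the new double bond carries two methyl groups. Alkylating an acetate enolate with a prenyl electrophile would give the same ester less cleanly.

## Roads not taken

**Alternative 1: ring B by benzannulation.**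
- Cut: ring B is removed (bonds C1′–C2′, C2′–C3′, C4′–C5′), leading to the chromone-bound diazo enone A2 and the siloxyalkyne A3.
- Forward key step: irradiation of A2 would trigger a Wolff rearrangement; ketene–alkyne [2+2] addition to A3, four-electron ring opening and six-electron closure would give phenol A1.
- Merits: an explored class of benzannulation, neutral conditions, and a ring B whose oxygens are born different (free 2′-hydroxyl, silyl ether at O4′).
- Weak points:
  - The key step is spent on the ring that can be bought. Ring A of A2, with the prenyl group already between two oxygens, must come from another method, so the central problem is only moved.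
  - The chromone and the prenyl alkene are themselves reactive under irradiation and towards ketenes.
  - The annulation leaves a C3′ silyl group to be removed under acid.
  - The 5-methyl ether of A1 must then be cleaved by a Lewis acid next to the prenyl group while the 7-methyl ether stays.
- Comparison: in precedent for the key reaction type this road is ahead, since the chosen cascade is untested on a pyranone. Against that the chosen plan sets a key step that itself fixes the prenyl position, a product (14) two mild steps from 16 instead of three harsher ones, and much shorter access to its precursors.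

**Alternative 2: ring A by cycloaddition.**
- Cut: ring A at C4a–C5 and C8–C8a.
- Forward key step: diene A5, a silyl ketene acetal carrying the prenyl group and the future 7-methoxyl, would add across the sulfinyl-bearing double bond of pyranone A6. Loss of the sulfenic acid and of an alkoxy group would aromatise the adduct to A4, which is the same compound as 15.
- Merits: it also builds ring A around the prenyl group, and it is better in one respect: the 7-methoxyl arrives with the diene, so the selective methylation (step 6) is not needed.
- Weak points:
  - A 3-aryl-4-pyranone is a vinylogous ester and a reluctant dienophile even with a sulfinyl group.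
  - A5 is tetrasubstituted, sensitive to hydrolysis and hindered in its s-cis form by the central prenyl group.
  - Regiochemistry rests on polarity matching, not on connectivity.
  - A6 needs a pyranone synthesis plus sulfenylation and oxidation, and A5 needs several steps of its own.
- Comparison: the step saved at the end is outweighed by the longer preparation of both partners. The chosen plan answers with partners made from bulk chemicals (8 in three steps, 12 in one), an anionic pathway whose regiochemistry cannot go wrong, and a routine methylation.

**Alternative 3: ring C by aryne insertion.**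
- Cut: ring C at C8a–O1, C4a–C4 and O1–C2.
- Forward key step: the aryne set free by fluoride from silyl triflate A8 would insert into the C–O bond of acrylic acid A9, and the phenoxide formed would displace the β-methoxyl to close chromone A7.
- Merits: the most convergent plan, with rings A and B complete before they meet. Acyl–oxygen insertion of arynes into carboxylic acids with ring closure to chromones is a known reaction type, and the methoxyl next to the aryne bond steers the carboxylate oxygen to the right carbon. In convergence and in precedent for the ring-forming event this road is at least equal to the chosen one.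
- Weak points:
  - A8 is a pentasubstituted benzene with the prenyl group between two methoxyls plus a silyl group and a triflate; its multistep preparation brings the regiochemical problem back.
  - The prenyl alkene is an ene partner for arynes.
  - A7 carries two methyl ethers on ring A, so the end-game needs a Lewis-acid demethylation at O5 beside the prenyl group, the setting for chroman formation.
- Comparison: the chosen plan gives up late convergence but obtains the two ring A oxygens differentiated and unprotected (14) and uses no Lewis acid once the prenyl group is in place.

Key step: step 5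

Remark (assumption on the chemistry): 6 and 7 are written as keto tautomers although both should exist as chelated enols; the enamine geometry of 7 is not defined and is irrelevant to ring closure.

**Step 1**
Reactants: 1 2,4-dihydroxyphenylacetic acid
Product: 3 [2,4-bis(methoxymethoxy)phenyl]acetic acid, via methoxymethyl ester 2 (not isolated)
Conditions: MOMCl (4 equiv), iPr2NEt (5 equiv), CH2Cl2, 0 °C → rt; then LiOH, THF/H2O, rt; 1 M HCl to pH 4, 0 °C
Reagents that add atoms: chloromethyl methyl ether, COCCl; lithium hydroxide, [Li+].[OH-]
Why: O-alkylation of the carboxylate and both phenoxides (acetal protection), then acyl–oxygen saponification of the labile methoxymethyl ester, which leaves the aryl acetals intact; masking the ortho hydroxyl also blocks lactonisation to the benzofuranone.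

**Step 2**
Reactants: 3 [2,4-bis(methoxymethoxy)phenyl]acetic acid; 4 methyl acetoacetate
Product: 6 methyl 2-acetyl-4-[2,4-bis(methoxymethoxy)phenyl]-3-oxobutanoate, via acyl imidazolide 5 (not isolated)
Conditions: CDI, THF, rt; then 4, MgCl2, Et3N, MeCN, 0 °C → rt; aq. citric acid
Reagents that add atoms: none
Why: Activation as the imidazolide avoids HCl, which would cleave the acetals; soft enolisation of 4 with MgCl2/Et3N gives a chelated magnesium enolate that is acylated at carbon (crossed Claisen-type C-acylation). The acidic triacylmethane stays as its magnesium chelate until the mild acidic work-up.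

**Step 3**
Reactants: 6 methyl 2-acetyl-4-[2,4-bis(methoxymethoxy)phenyl]-3-oxobutanoate
Product: 8 methyl 5-[2,4-bis(methoxymethoxy)phenyl]-2-methyl-4-oxo-4H-pyran-3-carboxylate, via enaminone 7 (not isolated)
Conditions: Me2NCH(OMe)2 (1.05 equiv), toluene, rt → 50 °C; then AcOH, rt
Reagents that add atoms: N,N-dimethylformamide dimethyl acetal, COC(OC)N(C)C
Why: Amide-acetal condensation (enaminone formation) should occur at the benzylic methylene, the most acidic C–H beside the tricarbonyl core, as with benzyl ketones and deoxybenzoins; the enol oxygen of the acetyl group then displaces dimethylamine by addition–elimination (6-endo closure) to give the 4-pyranone, the acyclic counterpart of isoflavone ring closure. The reagent is kept to one equivalent because the C2 methyl group of 8 is itself activated.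

**Step 4**
Reactants: 9 2-methylbut-3-en-2-ol; 10 trimethyl orthoacetate
Product: 12 methyl 5-methylhex-4-enoate, via ketene acetal 11 (not isolated)
Conditions: EtCO2H (cat.), excess 10, 110 → 140 °C, MeOH distilled off
Reagents that add atoms: none
Why: Johnson–Claisen rearrangement: acid-catalysed exchange and loss of methanol give ketene acetal 11, whose [3,3]-sigmatropic shift carries the two-carbon ester unit to the alkene terminus; the new double bond bears two identical methyl groups, so no geometry arises.

**Step 5**
Reactants: 8 methyl 5-[2,4-bis(methoxymethoxy)phenyl]-2-methyl-4-oxo-4H-pyran-3-carboxylate; 12 methyl 5-methylhex-4-enoate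
Product: 14 3-[2,4-bis(methoxymethoxy)phenyl]-5,7-dihydroxy-6-(3-methylbut-2-enyl)-4H-chromen-4-one, via pyranonylmethyl ketone 13 (not isolated)
Conditions: LiN(iPr)2 (1.1 equiv), THF, −78 °C; 12 (1.3 equiv), −78 → −20 °C; then LiN(iPr)2 (2.5 equiv), −78 → 0 °C; AcOH quench
Reagents that add atoms: none
Why: Proposed new method: a lateral-carbanion Claisen–Dieckmann benzannulation has not been described for a 2-methyl-4-pyranone-3-carboxylate; the closest known reaction type is the acylation of ortho-toluate lateral carbanions by esters with Dieckmann-type closure to naphthalene-1,3-diols, next to the lateral metalation and acylation of 2-methyl-4-pyranones. The first charge of LiN(iPr)2 removes a proton from the C2 methyl group of 8, the only C–H vinylogous to both the ring carbonyl and the ester, and the extended enolate adds through its exocyclic carbon to the ester carbonyl of 12; loss of methoxide forms C7–C8 and gives ketone 13, which rests as its doubly stabilised C8 enolate. Because the amide is consumed before 12 is added and the released methoxide can carry the acidic proton of 13, enolisation of 12 is kept small in this stage. The second charge of LiN(iPr)2 deprotonates 13 at the prenyl-bearing methylene to a 1,3-dianion, whose more reactive terminal carbon (C6) attacks the neighbouring pyranone ester and forms C5–C6. This ring A closure is 6-(enolendo)-exo-trig, a favoured mode that is helped by the cis arrangement of the two arms on the C2=C3 bond of the pyranone. Loss of methoxide and tautomerisation give the resorcinol bis-phenoxide, an irreversible sink; no stereocentre is formed. The step needs lateral deprotonation rather than amide addition at the unsubstituted pyranone CH (secured by the double activation of the methyl group, the hindered base and −78 °C) and closure through carbon rather than oxygen (secured by the dianion, since the monoanion could only lactonise through its enolate oxygen). The position of the prenyl group between O5 and O7 is fixed by the connectivity of 12 and needs no control.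

**Step 6**
Reactants: 14 3-[2,4-bis(methoxymethoxy)phenyl]-5,7-dihydroxy-6-(3-methylbut-2-enyl)-4H-chromen-4-one
Product: 15 3-[2,4-bis(methoxymethoxy)phenyl]-5-hydroxy-7-methoxy-6-(3-methylbut-2-enyl)-4H-chromen-4-one
Conditions: MeI (1.2 equiv), K2CO3 (1.5 equiv), acetone, rt
Reagents that add atoms: iodomethane, CI
Why: Williamson O-methylation; the 7-hydroxyl is a vinylogous carboxylic acid and is deprotonated by K2CO3, whereas the 5-hydroxyl is hydrogen-bonded to the C4 carbonyl and ring B is masked, so only O7 should react at room temperature.

**Step 7**
Reactants: 15 3-[2,4-bis(methoxymethoxy)phenyl]-5-hydroxy-7-methoxy-6-(3-methylbut-2-enyl)-4H-chromen-4-one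
Product: 16 7-O-methylluteone, 3-(2,4-dihydroxyphenyl)-5-hydroxy-7-methoxy-6-(3-methylbut-2-enyl)-4H-chromen-4-one
Conditions: HCl (1.25 M in MeOH), THF, 35 °C
Reagents that add atoms: none
Why: Acid-catalysed acetal solvolysis (transacetalisation to dimethoxymethane) frees both ring B phenols; dilute methanolic acid at mild temperature is chosen because stronger acid would add the 5-hydroxyl across the prenyl double bond.

## Compound list

1 | 2,4-dihydroxyphenylacetic acid | OC(=O)Cc1ccc(O)cc1O | starting material
2 | methoxymethyl [2,4-bis(methoxymethoxy)phenyl]acetate | COCOC(=O)Cc1ccc(OCOC)cc1OCOC | intermediate (not isolated)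
3 | [2,4-bis(methoxymethoxy)phenyl]acetic acid | OC(=O)Cc1ccc(OCOC)cc1OCOC | intermediate
4 | methyl acetoacetate | COC(=O)CC(C)=O | starting material
5 | 2-[2,4-bis(methoxymethoxy)phenyl]-1-(1H-imidazol-1-yl)ethan-1-one | O=C(Cc1ccc(OCOC)cc1OCOC)n1ccnc1 | intermediate (not isolated)
6 | methyl 2-acetyl-4-[2,4-bis(methoxymethoxy)phenyl]-3-oxobutanoate | COC(=O)C(C(C)=O)C(=O)Cc1ccc(OCOC)cc1OCOC | intermediate
7 | methyl 2-acetyl-4-[2,4-bis(methoxymethoxy)phenyl]-5-(dimethylamino)-3-oxopent-4-enoate (enamine geometry not defined) | COC(=O)C(C(C)=O)C(=O)C(=CN(C)C)c1ccc(OCOC)cc1OCOC | intermediate (not isolated)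
8 | methyl 5-[2,4-bis(methoxymethoxy)phenyl]-2-methyl-4-oxo-4H-pyran-3-carboxylate | COC(=O)c1c(C)occ(-c2ccc(OCOC)cc2OCOC)c1=O | intermediate
9 | 2-methylbut-3-en-2-ol | C=CC(C)(C)O | starting material
10 | trimethyl orthoacetate | COC(C)(OC)OC | starting material
11 | 3-[(1-methoxyethenyl)oxy]-3-methylbut-1-ene | C=C(OC)OC(C)(C)C=C | intermediate (not isolated)
12 | methyl 5-methylhex-4-enoate | COC(=O)CCC=C(C)C | intermediate
13 | methyl 5-[2,4-bis(methoxymethoxy)phenyl]-2-(6-methyl-2-oxohept-5-enyl)-4-oxo-4H-pyran-3-carboxylate | COC(=O)c1c(CC(=O)CCC=C(C)C)occ(-c2ccc(OCOC)cc2OCOC)c1=O | intermediate (not isolated)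
14 | 3-[2,4-bis(methoxymethoxy)phenyl]-5,7-dihydroxy-6-(3-methylbut-2-enyl)-4H-chromen-4-one | Oc1cc2occ(-c3ccc(OCOC)cc3OCOC)c(=O)c2c(O)c1CC=C(C)C | intermediate
15 | 3-[2,4-bis(methoxymethoxy)phenyl]-5-hydroxy-7-methoxy-6-(3-methylbut-2-enyl)-4H-chromen-4-one | COc1cc2occ(-c3ccc(OCOC)cc3OCOC)c(=O)c2c(O)c1CC=C(C)C | intermediate
16 | 7-O-methylluteone, 3-(2,4-dihydroxyphenyl)-5-hydroxy-7-methoxy-6-(3-methylbut-2-enyl)-4H-chromen-4-one | COc1cc2occ(-c3ccc(O)cc3O)c(=O)c2c(O)c1CC=C(C)C | target

## Step count and least certain steps

Total: 7 steps. Longest linear sequence: 6 steps (1 → 3 → 6 → 8 → 14 → 15 → 16); step 4 is a one-step branch.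

**Step 5 (key step, proposed new method).**
- Most likely failure: proton transfer outruns C–C bond formation. Ketone 13 is far more acidic than 8 and can quench the lateral anion, and any free amide enolises 12. In the closing stage the monoanion may close through its enolate oxygen, or the amide may add to the unsubstituted pyranone CH with ring opening.
- Fallback (known chemistry), setting out from 12 and 8 and returning at 14:
  - 12 is converted with MeNH(OMe)·HCl and iPrMgCl into N-methoxy-N,5-dimethylhex-4-enamide F1.
  - The lateral anion of 8 (LiN(iPr)2, THF, −78 °C) is acylated by F1. Its tetrahedral adduct survives until the quench, so no acidic ketone is present beside the carbanion, and 13 is now isolated.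
  - 13 is closed with KOtBu in THF (or NaOMe in MeOH) under equilibrating conditions, where any lactone reopens and only C-cyclisation leads to the aromatic sink 14.
  - Both operations are standard carbonyl chemistry: ketone synthesis from a stabilised carbanion and an N-methoxy-N-methylamide, and alkoxide-mediated Claisen cyclisation of a 5-oxo ester to a 1,3-dione.

**Step 3.**
- Most likely failure: a second condensation of the amide acetal at the activated C2 methyl group of the pyranone once it has formed, condensation at the acetyl methyl group instead of the benzylic methylene, or O-methylation of the acidic enol by the reagent.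
- Fallback, setting out from 3 (with 4) and returning at 8; the one-carbon unit is fixed on the benzylic carbon before the tricarbonyl exists:
  - 3 is esterified (MeI, K2CO3, DMF) to methyl [2,4-bis(methoxymethoxy)phenyl]acetate F2.
  - Claisen formylation (HCO2Me, NaH) and O-methylation of the enolate (Me2SO4) give methyl (E)-2-[2,4-bis(methoxymethoxy)phenyl]-3-methoxyprop-2-enoate F3.
  - Saponification (LiOH) gives (E)-2-[2,4-bis(methoxymethoxy)phenyl]-3-methoxyprop-2-enoic acid F4.
  - CDI activation and C-acylation of the MgCl2/Et3N enolate of 4 give methyl (4E)-2-acetyl-4-[2,4-bis(methoxymethoxy)phenyl]-5-methoxy-3-oxopent-4-enoate F5.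
  - The enol oxygen of F5 displaces the methoxyl by addition–elimination to close 8.

**Step 2.**
- Most likely failure: deprotonation of the arylacetyl imidazolide at its benzylic carbon (ketene formation, self-acylation), and retro-Claisen loss of the acetyl group from the crowded triacylmethane on work-up.
- Fallback, setting out from 3 (through 5) and returning at 6; the order of the two acylations is reversed:
  - Decarboxylative malonate half-ester chain extension of 5 (methyl potassium malonate, MgCl2, Et3N) gives methyl 4-[2,4-bis(methoxymethoxy)phenyl]-3-oxobutanoate F6.
  - F6 is C-acetylated with the small, reactive AcCl (MgCl2, pyridine, CH2Cl2) to 6.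

**Step 7.**
- Most likely failure: acid-promoted addition of the chelated 5-hydroxyl, or of methanol, to the prenyl double bond during acetal solvolysis.
- Fallback, setting out from 15 and returning at 16; the acetals are exchanged for silyl ethers without protic acid:
  - TMSOTf and 2,2′-bipyridyl in CH2Cl2 at 0 °C give 3-[2,4-bis(trimethylsilyloxy)phenyl]-5-hydroxy-7-methoxy-6-(3-methylbut-2-enyl)-4H-chromen-4-one F7.
  - F7 is hydrolysed with water at neutral pH to 16.

## Further compounds

F1 | step 5 | N-methoxy-N,5-dimethylhex-4-enamide | CON(C)C(=O)CCC=C(C)C
F2 | step 3 | methyl [2,4-bis(methoxymethoxy)phenyl]acetate | COC(=O)Cc1ccc(OCOC)cc1OCOC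
F3 | step 3 | methyl (E)-2-[2,4-bis(methoxymethoxy)phenyl]-3-methoxyprop-2-enoate | CO/C=C(/C(=O)OC)c1ccc(OCOC)cc1OCOC
F4 | step 3 | (E)-2-[2,4-bis(methoxymethoxy)phenyl]-3-methoxyprop-2-enoic acid | CO/C=C(/C(O)=O)c1ccc(OCOC)cc1OCOC
F5 | step 3 | methyl (4E)-2-acetyl-4-[2,4-bis(methoxymethoxy)phenyl]-5-methoxy-3-oxopent-4-enoate | COC(=O)C(C(C)=O)C(=O)/C(=C/OC)c1ccc(OCOC)cc1OCOC
F6 | step 2 | methyl 4-[2,4-bis(methoxymethoxy)phenyl]-3-oxobutanoate | COC(=O)CC(=O)Cc1ccc(OCOC)cc1OCOC
F7 | step 7 | 3-[2,4-bis(trimethylsilyloxy)phenyl]-5-hydroxy-7-methoxy-6-(3-methylbut-2-enyl)-4H-chromen-4-one | COc1cc2occ(-c3ccc(O[Si](C)(C)C)cc3O[Si](C)(C)C)c(=O)c2c(O)c1CC=C(C)C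
A1 | alternative 1 | 3-[2-hydroxy-4-(triisopropylsilyloxy)-3-(trimethylsilyl)phenyl]-5,7-dimethoxy-6-(3-methylbut-2-enyl)-4H-chromen-4-one | COc1cc2occ(-c3ccc(O[Si](C(C)C)(C(C)C)C(C)C)c([Si](C)(C)C)c3O)c(=O)c2c(OC)c1CC=C(C)C
A2 | alternative 1 | (E)-3-(4-diazo-3-oxobut-1-enyl)-5,7-dimethoxy-6-(3-methylbut-2-enyl)-4H-chromen-4-one | COc1cc2occ(/C=C/C(=O)C=[N+]=[N-])c(=O)c2c(OC)c1CC=C(C)C
A3 | alternative 1 | triisopropyl{[(trimethylsilyl)ethynyl]oxy}silane | CC(C)[Si](OC#C[Si](C)(C)C)(C(C)C)C(C)C
A4 | alternative 2 | 3-[2,4-bis(methoxymethoxy)phenyl]-5-hydroxy-7-methoxy-6-(3-methylbut-2-enyl)-4H-chromen-4-one | COc1cc2occ(-c3ccc(OCOC)cc3OCOC)c(=O)c2c(O)c1CC=C(C)C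
A5 | alternative 2 | {[1,3-dimethoxy-2-(3-methylbut-2-enyl)buta-1,3-dienyl]oxy}trimethylsilane (ketene acetal geometry not defined) | C=C(OC)C(CC=C(C)C)=C(OC)O[Si](C)(C)C
A6 | alternative 2 | 3-[2,4-bis(methoxymethoxy)phenyl]-5-(phenylsulfinyl)-4H-pyran-4-one (racemic at sulfur) | O=c1c(-c2ccc(OCOC)cc2OCOC)cocc1S(=O)c1ccccc1
A7 | alternative 3 | 3-[2,4-bis(methoxymethoxy)phenyl]-5,7-dimethoxy-6-(3-methylbut-2-enyl)-4H-chromen-4-one | COc1cc2occ(-c3ccc(OCOC)cc3OCOC)c(=O)c2c(OC)c1CC=C(C)C
A8 | alternative 3 | 3,5-dimethoxy-4-(3-methylbut-2-enyl)-2-(trimethylsilyl)phenyl trifluoromethanesulfonate | COc1cc(OS(=O)(=O)C(F)(F)F)c([Si](C)(C)C)c(OC)c1CC=C(C)C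
A9 | alternative 3 | (E)-2-[2,4-bis(methoxymethoxy)phenyl]-3-methoxyprop-2-enoic acid | CO/C=C(/C(O)=O)c1ccc(OCOC)cc1OCOC
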